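The synthesis cuts the dihydrofuran ring at both of its bonds to ring A, C3–C3a and O1–C7a (benzofuran numbering). This turns O1–C2–C3 into a terminal (R)-epoxide and ring A into a 4-iodoacetophenone. One palladium/norbornene (Catellani-type) annulation rejoins them: the C–H next to iodine is alkylated by the epoxide CH2, and the released alkoxide closes on the iodine-bearing carbon. The step exploits three features. C7a lies para to the ketone. C3a–H is the only unshielded C–H beside C7a, because C7–H is flanked by the C6 oxygen. The C2–O1 bond is never broken, so C2 comes from the chiral pool. Acetal cleavage and a Claisen–Schmidt condensation finish the chalcone.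

Key step: step 3

Assumption: 1-(2-hydroxy-4-iodophenyl)ethanone, methyl (R)-glycidate and 2,2-dimethylchroman-6-carbaldehyde are taken as catalogue compounds. The target stereocentre (C2 of the dihydrobenzofuran) is read from the SMILES as (R).

Step 1
Reactants: 1 1-(2-hydroxy-4-iodophenyl)ethanone
Product: 2 1-[4-iodo-2-(methoxymethoxy)phenyl]ethanone
Conditions: NaH (1.1 equiv), MOMCl (1.2 equiv), DMF, 0 °C → rt
Reagents that add atoms: chloromethyl methyl ether (MOMCl), COCCl
Why: Williamson-type O-alkylation: one equivalent of NaH removes only the phenol proton, which is far more acidic than the acetyl CH3, and the phenoxide is captured by the very reactive chloromethyl ether while the aryl iodide stays inert.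

Step 2
Reactants: 3 methyl (2R)-oxirane-2-carboxylate (methyl (R)-glycidate)
Product: 6 (2R)-2-[2-(methoxymethoxy)propan-2-yl]oxirane, via epoxy ketone 4 (not isolated), via lithium alkoxide 5 (not isolated)
Conditions: MeLi (2.1 equiv), Et2O/THF, −78 °C; then MOMCl (2.5 equiv), −78 → 0 °C
Reagents that add atoms: methyllithium, [Li]C; chloromethyl methyl ether (MOMCl), COCCl
Why: Double 1,2-addition of an organolithium to an ester followed by Williamson-type trapping of the tertiary alkoxide: at −78 °C the ester and the ketone 4 derived from it react much faster than the unactivated oxirane, the oxirane CH stereocentre comes unchanged from the chiral pool, and capping in the same flask leaves alkoxide 5 little time for Payne rearrangement and spares the isolation of a volatile, water-soluble epoxy alcohol.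

Step 3
Reactants: 2 1-[4-iodo-2-(methoxymethoxy)phenyl]ethanone; 6 (2R)-2-[2-(methoxymethoxy)propan-2-yl]oxirane (2 equiv)
Product: 7 1-[(2R)-6-(methoxymethoxy)-2-[2-(methoxymethoxy)propan-2-yl]-2,3-dihydro-1-benzofuran-5-yl]ethanone
Conditions: Pd(OAc)2 (10 mol %), XPhos (20 mol %), potassium 5-norbornene-2-carboxylate (0.5 equiv), K2CO3 (2 equiv), NMP, 80 °C, argon
Reagents that add atoms: none
Why: Catellani-type palladium/norbornene annulation of an aryl iodide with a terminal epoxide, a known reaction type: zerovalent palladium inserts into the C–I bond of 2, the norbornene carbopalladates, and concerted metalation–deprotonation of the adjacent C5–H of 2 (the later C3a) gives the aryl–norbornyl palladacycle. This electron-rich palladacycle opens 6 by SN2 attack at its unsubstituted CH2 to a tetravalent palladium alkoxide, aryl–CH2 reductive elimination makes the C3–C3a bond, norbornene is expelled by β-carbon elimination, and the tethered secondary alkoxide then sits on the divalent aryl–palladium centre at the former C–I carbon. The dihydrofuran ring closes there by C(aryl)–O reductive elimination from a six-membered oxapalladacycle (O1–C7a bond), so the whole is a formal (3+2) annulation of the O1–C2–C3 unit onto the C3a–C7a edge of ring A. No stereocentre is created: C2 is the oxirane CH whose C–O bond is never broken, so (R)-6 should be carried into (R)-7 with retention, as is known for enantiopure epoxides in this reaction. The step needs site selectivity between the two C–H bonds ortho to iodine and a stop after one alkylation, and both rest on the OMOM group, whose CH2 is turned by the neighbouring acetyl group towards C3–H of 2 (the later C7) and shields it, standing in for the ortho substituent that this chemistry normally wants. The para acetyl group speeds up oxidative addition and C–O reductive elimination, the MOM cap on the tertiary oxygen rules out closure to the isomeric chroman and Payne rearrangement, and the weak carbonate base together with fast norbornene capture should keep ketone α-arylation down.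

Step 4
Reactants: 7 1-[(2R)-6-(methoxymethoxy)-2-[2-(methoxymethoxy)propan-2-yl]-2,3-dihydro-1-benzofuran-5-yl]ethanone
Product: 9 1-[(2R)-6-hydroxy-2-(2-hydroxypropan-2-yl)-2,3-dihydro-1-benzofuran-5-yl]ethanone, via mono-MOM phenol 8 (not isolated)
Conditions: aq. HCl (3 M)/MeOH, 50 °C
Reagents that add atoms: none
Why: Acid-catalysed acetal exchange (methanolysis of MOM ethers): the aryl acetal next to the ketone should go first and the tertiary alkyl acetal follows, while the ring C2–O1 and the tertiary C–O bonds stay intact because a cation next to the oxygen-bearing C2 is disfavoured, so C2 is not touched.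

Step 5
Reactants: 9 1-[(2R)-6-hydroxy-2-(2-hydroxypropan-2-yl)-2,3-dihydro-1-benzofuran-5-yl]ethanone; 10 2,2-dimethyl-3,4-dihydro-2H-chromene-6-carbaldehyde
Product: 12 (2E)-3-(2,2-dimethyl-3,4-dihydro-2H-chromen-6-yl)-1-[(2R)-6-hydroxy-2-(2-hydroxypropan-2-yl)-2,3-dihydro-1-benzofuran-5-yl]prop-2-en-1-one (CNP0327385.2), via aldol adduct 11 (not isolated)
Conditions: KOH (10 equiv, 50 % aq.), EtOH, rt; then cold 1 M HCl to pH 5
Reagents that add atoms: none
Why: Claisen–Schmidt condensation (crossed aldol addition and E1cB dehydration) as is routine for 2-hydroxyacetophenones: 10 cannot enolise, the conjugated (E)-alkene is the thermodynamic outcome, the product rests as its phenoxide in the strongly basic medium, which disfavours closure to the flavanone, and C2 carries no acidic hydrogen.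

Compound list
1 | 1-(2-hydroxy-4-iodophenyl)ethanone | CC(=O)c1ccc(I)cc1O | starting material
2 | 1-[4-iodo-2-(methoxymethoxy)phenyl]ethanone | CC(=O)c1ccc(I)cc1OCOC | intermediate
3 | methyl (2R)-oxirane-2-carboxylate | COC(=O)[C@H]1CO1 | starting material
4 | 1-[(2R)-oxiran-2-yl]ethanone (not isolated) | CC(=O)[C@H]1CO1 | intermediate
5 | lithium 2-[(2R)-oxiran-2-yl]propan-2-olate (not isolated) | [Li+].CC(C)([O-])[C@H]1CO1 | intermediate
6 | (2R)-2-[2-(methoxymethoxy)propan-2-yl]oxirane | COCOC(C)(C)[C@H]1CO1 | intermediate
7 | 1-[(2R)-6-(methoxymethoxy)-2-[2-(methoxymethoxy)propan-2-yl]-2,3-dihydro-1-benzofuran-5-yl]ethanone | CC(=O)c1cc2c(cc1OCOC)O[C@@H](C(C)(C)OCOC)C2 | intermediate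
8 | 1-[(2R)-6-hydroxy-2-[2-(methoxymethoxy)propan-2-yl]-2,3-dihydro-1-benzofuran-5-yl]ethanone (not isolated) | CC(=O)c1cc2c(cc1O)O[C@@H](C(C)(C)OCOC)C2 | intermediate
9 | 1-[(2R)-6-hydroxy-2-(2-hydroxypropan-2-yl)-2,3-dihydro-1-benzofuran-5-yl]ethanone | CC(=O)c1cc2c(cc1O)O[C@@H](C(C)(C)O)C2 | intermediate
10 | 2,2-dimethyl-3,4-dihydro-2H-chromene-6-carbaldehyde | CC1(C)CCc2cc(C=O)ccc2O1 | starting material
11 | β-hydroxy ketone from 9 and 10, carbinol centre undefined (not isolated) | CC1(C)CCc2cc(C(O)CC(=O)c3cc4c(cc3O)O[C@@H](C(C)(C)O)C4)ccc2O1 | intermediate
12 | (2E)-3-(2,2-dimethyl-3,4-dihydro-2H-chromen-6-yl)-1-[(2R)-6-hydroxy-2-(2-hydroxypropan-2-yl)-2,3-dihydro-1-benzofuran-5-yl]prop-2-en-1-one | CC1(C)CCc2cc(/C=C/C(=O)c3cc4c(cc3O)O[C@@H](C(C)(C)O)C4)ccc2O1 | target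

Total step count: 5. Longest linear sequence: 4 steps (3 → 6 → 7 → 9 → 12, or equally 1 → 2 → 7 → 9 → 12).

Steps most likely to fail

**Step 3.**
- What may go wrong: 2 has no substituent ortho to iodine, so norbornene extrusion after the first alkylation may be slow.
  - A second palladation at the shielded C–H, retention of norbornene in the product, or direct reactions at the ipso carbon could then compete. The ipso reactions are ketone α-arylation and hydrodeiodination after β-hydride loss from the secondary alkoxide.
  - The branched carbon next to the oxirane may also slow the ring opening.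
- Fallback: it sets out from 6 and comes back to the route at 7. It makes the two bonds one after the other, with the regiochemistry fixed by a halogen pattern.
  - Commercial 1-(5-bromo-4-fluoro-2-hydroxyphenyl)ethanone F1 is capped as in step 1 to 1-[5-bromo-4-fluoro-2-(methoxymethoxy)phenyl]ethanone F2.
  - F2 is joined to 6 by a nickel-catalysed reductive cross-electrophile coupling (NiCl2(dme), 2,2'-bipyridine, NaI, Et3N·HCl, Mn powder, DMPU, rt). Iodide opens the oxirane at CH2 and the aryl–nickel species takes up the primary alkyl fragment.
  - This should give 1-{4-fluoro-5-[(2R)-2-hydroxy-3-(methoxymethoxy)-3-methylbutyl]-2-(methoxymethoxy)phenyl}ethanone F3 with the carbinol centre untouched.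
  - Cs2CO3 in DMSO at 80 °C then closes O1–C7a by intramolecular SNAr on the fluoride para to the ketone, giving 7.

**Step 2.**
- What may go wrong: O-alkylation of the hindered tertiary lithium alkoxide may be slow. Payne-type migration of the oxirane or its opening by chloride could then compete, and the small product may be lost on isolation.
- Fallback: it sets out from 3 and comes back to the route at 9. It gives up the cap on the tertiary oxygen altogether.
  - MeMgBr (2.2 equiv, THF, −78 °C) with a cold NH4Cl quench and careful distillation gives (2R)-2-(oxiran-2-yl)propan-2-ol F4.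
  - F4 is used uncapped with 2 under the conditions of step 3. The secondary oxygen is delivered to palladium as the alkoxide by the ring opening itself, while the tertiary hydroxyl stays protonated under carbonate. Closure through the six-membered oxapalladacycle should therefore outrun the seven-membered alternative.
  - The product is 1-[(2R)-2-(2-hydroxypropan-2-yl)-6-(methoxymethoxy)-2,3-dihydro-1-benzofuran-5-yl]ethanone F5.
  - The acid treatment of step 4 then removes the single aryl acetal and gives 9.

**Step 5.**
- What may go wrong: enolisation of a ketone that already carries a phenoxide may be sluggish, and partial closure to the flavanone may occur during the condensation or the acidic work-up.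
- Fallback: it sets out from 7 (with 10) and comes back to the route at 12. It reverses the order of condensation and deprotection.
  - The fully capped ketone 7, which enolises more readily and cannot cyclise, is condensed with 10 (KOH, EtOH, rt). This gives (2E)-3-(2,2-dimethyl-3,4-dihydro-2H-chromen-6-yl)-1-[(2R)-6-(methoxymethoxy)-2-[2-(methoxymethoxy)propan-2-yl]-2,3-dihydro-1-benzofuran-5-yl]prop-2-en-1-one F6.
  - Both acetals of F6 are then cleaved with HCl in MeOH at 40–50 °C under close monitoring to give 12.

Further compounds
F1 | step 3 | 1-(5-bromo-4-fluoro-2-hydroxyphenyl)ethanone | CC(=O)c1cc(Br)c(F)cc1O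
F2 | step 3 | 1-[5-bromo-4-fluoro-2-(methoxymethoxy)phenyl]ethanone | CC(=O)c1cc(Br)c(F)cc1OCOC
F3 | step 3 | 1-{4-fluoro-5-[(2R)-2-hydroxy-3-(methoxymethoxy)-3-methylbutyl]-2-(methoxymethoxy)phenyl}ethanone | CC(=O)c1cc(C[C@@H](O)C(C)(C)OCOC)c(F)cc1OCOC
F4 | step 2 | (2R)-2-(oxiran-2-yl)propan-2-ol | CC(C)(O)[C@H]1CO1
F5 | step 2 | 1-[(2R)-2-(2-hydroxypropan-2-yl)-6-(methoxymethoxy)-2,3-dihydro-1-benzofuran-5-yl]ethanone | CC(=O)c1cc2c(cc1OCOC)O[C@@H](C(C)(C)O)C2
F6 | step 5 | (2E)-3-(2,2-dimethyl-3,4-dihydro-2H-chromen-6-yl)-1-[(2R)-6-(methoxymethoxy)-2-[2-(methoxymethoxy)propan-2-yl]-2,3-dihydro-1-benzofuran-5-yl]prop-2-en-1-one | CC1(C)CCc2cc(/C=C/C(=O)c3cc4c(cc3OCOC)O[C@@H](C(C)(C)OCOC)C4)ccc2O1
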